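**Conventions.** Lignan numbering is used throughout: C1 (acetoxy-bearing fusion carbon), C2 (CH bearing the 4-hydroxy-3-methoxyphenyl group), O3, C4 (CH2), C5 (fusion CH), C6 (CH bearing the 3,4-dimethoxyphenyl group), O7, C8 (CH2). Ring A is C1–C2–O3–C4–C5 and ring B is C5–C6–O7–C8–C1.

**Remark on the chemistry (assumption).** The catalyst enantiomer in step 3 is chosen by analogy: the D-fructose-derived ketone gives the (R)-configured ArCH carbon with (E)-1-arylalkenes, so the (S) centre needed here calls for the L-fructose-derived ketone. This ketone is taken to be available (it is made from L-sorbose).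

## Analysis of the target

The target is a cis-fused 2,6-diaryl-3,7-dioxabicyclo[3.3.0]octane carrying a tertiary acetate at the fusion carbon C1. It has four contiguous stereocentres, C1 (S), C2 (R), C5 (R) and C6 (S). The C1 acetoxy group and H5 lie on the convex face, and both aryl groups are exo: the C2 aryl is cis to the C1 oxygen and the C6 aryl is cis to H5. The sensitive groups are the tertiary acetate (base, hydride, nucleophiles), the single free phenol beside three aryl methyl ethers, and the two electron-rich benzylic C–O bonds C2–O3 and C6–O7, which ionise under acid and can be hydrogenolysed. The difficulty is the lack of symmetry: the two aryl groups differ and only one fusion carbon is oxygenated, so each ring and each benzylic centre has to be built separately around a fully substituted, oxygenated C1. The strategy rests on the fact that the C1 oxygen and O3 on C2 sit on neighbouring carbons. Both can therefore come from one C1–C2 epoxide of a Stobbe-derived (E)-arylidene lactone in which the carboxyl carbon C4 already carries the oxygen that becomes O3. Opening that epoxide at C2 with the C4 carboxylate closes ring A and fixes C1 and C2 at once; the carbonyl left at C4 then makes C5 nucleophilic, and the C8 hydroxyl set free in the same event is the future O7.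

## Retrosynthetic reasoning

**O–benzyl bond (18 from 17).** The free phenol is unmasked last. A benzyl ether is chosen because it survives alkoxide, hydride, enolate and Lewis acid steps and leaves under neutral hydrogenolysis, which the tertiary acetate tolerates. The forward step has to cleave the aryl benzyl ether without hydrogenolysing C2–O3 or C6–O7.

**C1 O–acetyl bond (17 from 16).** The acetate is attached late because it would not survive the enolate and hydride steps, and because the free C1 alkoxide is needed earlier as a control element. The forward step is acylation of a hindered tertiary hydroxyl that is by then the only hydroxyl present.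

**Oxidation level at C4 (16 from 14, through 15).** No skeletal bond is cut here. Raising C4 to the carbonyl level turns ring A into a lactone, which makes C5 acidic and makes O3 an acyl oxygen. The forward reaction must reduce the lactone to the cyclic ether without ionising the benzylic C–O bonds.

**C6–O7 bond (14 from 13, and 13 from 12).** Ring B is opened at C6–O7 and not at C8–O7. C6 is a 3,4-dimethoxybenzylic carbon that ionises easily, so closure through the cation is stereoconvergent, whereas activation of C8 next to the C1 hydroxyl would invite epoxide formation. The forward closure has to place the aryl exo; 13 comes from 12 by freeing the C8 hydroxyl.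

**C5–C6 bond (12 from 10 and 11; 10 from 9).** This is an aldol bond between the α-carbon of the ring A lactone and aldehyde 11. It is cut here because it is the only C–C bond that joins the two halves and both partners are then simple. The forward reaction must add 11 to C5 on the face anti to the C1 oxygen so that C6 and C8 are cis; 10 is 9 with the primary C8 hydroxyl silylated.

**C2–O3 bond (9 from 7, through 8; key disconnection).** Cutting C2–O3 and joining the C1 oxygen to C2 gives an epoxide; returning the acyl group from O3 to the C8 oxygen gives the spiro-epoxy lactone 7. This is the place to cut because one operation then accounts for ring A, for the C1 hydroxyl and for the C2 configuration. The forward reaction must open the epoxide at C2 only, with inversion.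

**Epoxide (7 from 6).** Removing the epoxide oxygen leaves the (E)-arylidene lactone 6. The forward reaction is a catalyst-controlled epoxidation in which olefin geometry and face selection fix C1 and C2 together.

**C2=C1 bond and C8 oxidation level (6 from 4 through 5; 4 from 1 and 2 through 3).** The arylidene lactone is the reduced, lactonised form of a Stobbe half-ester. Cutting the C1=C2 double bond leads to aldehyde 1 and diester 2. The forward sequence has to deliver the (E) olefin and reduce only the ester carbon that becomes C8.

## Alternatives that were turned down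

**Alternative 1:** Ring B is disconnected at C6–O7 back to a C6 methylene, that is to the ring A tetrahydrofuran A2 with a 3,4-dimethoxybenzyl group on C5, the C1/C8 diol and the phenol as its acetate. In the forward key step a high-potential quinone oxidant abstracts hydride from the benzylic CH2 and the C8 hydroxyl traps the cation to give A1.
- In its favour: no C6 hydroxyl has to be carried, ring B is closed by C–H functionalisation, and the aryl acetate deactivates the C2–H bond toward the oxidant. On ring B economy it is stronger than the chosen route, which needs an aldol carbinol, a desilylation and an acid step.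
- Against it: the product A1 contains at C6 a 3,4-dimethoxybenzylic ether C–H that is easier to oxidise than the methylene of A2, so over-oxidation and ring cleavage threaten. A2 itself needs C1, C2 and C5 set on ring A, and this alternative gives no particular handle on that. The acetyl group ends on the phenol and not on C1, so an acetylation at C1 and a selective cleavage of the aryl acetate would still follow.
- In its place the chosen strategy offers a catalytic asymmetric origin for C1 and C2 and a ring B closure whose product is not exposed to an oxidant.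

**Alternative 2:** The shared C1–C5 bond is disconnected, leading to the eight-membered keto enol ether A4. In the forward key step a Lewis acid activates the C1 ketone, enol ether carbon C5 attacks it across the ring, and a silane reduces the C4 oxocarbenium ion to give A3.
- In its favour: both rings, C1 and C5 arise in one step, the cis fusion is enforced, and A3 is the same compound as 16, two steps from the target. On convergence and on the step count after the medium ring it is stronger than the chosen route.
- Against it: A4 is an eight-membered ring with a Z enol ether and an epimerisable C2 centre flanked by ketone, aryl and ether oxygen. Its assembly from two enantiopure aryl carbinol units and its ring closure are costly. The facial course of the transannular step, which must place both aryls exo, depends on a ring conformation that cannot be predicted with confidence.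
- In its place the chosen strategy offers short, well-precedented access to its key substrate and stereocontrol that follows from olefin geometry and a stereospecific substitution.

**Alternative 3:** O3 is removed from between C2 and C4, leading to the cis-fused 2-aryl cyclobutanone A6, a ketene–enol ether cycloadduct. In the forward key step a peracid inserts oxygen with migration of benzylic C2 to give the ring A lactone A5.
- In its favour: ring B with C6 is in place first, the cycloaddition forms C1–C2 and C4–C5 together and installs the oxygenated quaternary C1, and the migration proceeds with retention. A5 is the silyl ether of 14, so the end game would be the same. In bond-forming economy at the quaternary carbon it is stronger.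
- Against it: both candidates for migration, C2 and C5, are secondary, so regiochemistry rests on the benzylic preference alone. Peracid meets two electron-rich arenes. Ketene cycloadditions tend to place the larger ketene substituent on the concave face, so C2 would need epimerisation. The absolute configuration has to come from a pre-set C6 centre in a sensitive enol ether.
- In its place the chosen strategy offers a catalyst-controlled entry to C1 and C2 and no peracid step.

Key step: step 4

## Route

**Step 1**
Reactants: 1 4-(benzyloxy)-3-methoxybenzaldehyde (O-benzylvanillin); 2 dimethyl succinate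
Product: 4 (E)-4-[4-(benzyloxy)-3-methoxyphenyl]-3-(methoxycarbonyl)but-3-enoic acid, via paraconate lactone ester 3 (not isolated)
Conditions: NaOMe (2.2 equiv), MeOH, reflux; then 2 M HCl, 0 °C
Reagents that add atoms: none
Why: Stobbe condensation: the succinate enolate adds to 1, the aldolate closes to lactone 3, and E1cB ring opening gives the half-ester. The (E) isomer (aryl trans to CO2Me, cis to CH2CO2H) is the usual outcome.

**Step 2**
Reactants: 4 (E)-half-ester
Product: 6 (E)-4-[4-(benzyloxy)-3-methoxybenzylidene]dihydrofuran-2(3H)-one, via hydroxy acid 5 (not isolated)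
Conditions: KOH (1.0 equiv), EtOH; CaCl2, NaBH4, EtOH, −10 °C → rt; then 1 M HCl to pH 2–3, 0 °C → rt
Reagents that add atoms: none
Why: Chemoselective ester reduction: Ca(BH4)2 formed in the flask reduces the methyl ester of the potassium salt while the carboxylate is inert, and the γ-hydroxy acid 5 lactonises on mild acidification. The trisubstituted double bond should stay in place with its (E) geometry (aryl cis to the ring CH2C=O, trans to CH2O).

**Step 3**
Reactants: 6 (E)-arylidene lactone
Product: 7 (2S,3S)-2-[4-(benzyloxy)-3-methoxyphenyl]-1,5-dioxaspiro[2.4]heptan-6-one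
Conditions: 1,2:4,5-di-O-isopropylidene-β-L-erythro-2,3-hexodiulo-2,6-pyranose (0.3 equiv), KHSO5 (as 2KHSO5·KHSO4·K2SO4), K2CO3, Bu4NHSO4, MeCN–CH2(OMe)2–aq. Na2B4O7 buffer (pH 10.5), 0 °C; crude 7 used directly
Reagents that add atoms: potassium peroxymonosulfate, [K+].[O-]S(=O)(=O)OO
Why: Shi-type asymmetric epoxidation by the chiral dioxirane formed in the flask; arylidenecycloalkane-type trisubstituted (E)-olefins are a suitable substrate class and oxygen transfer is syn-stereospecific, so the aryl stays cis to C5. The L-fructose-derived ketone is expected to attack the face that gives the (S) benzylic carbon, which sets C1 (S) and C2 (S in 7) together.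

**Step 4**
Reactants: 7 spiro-epoxy lactone
Product: 9 (4S,5R)-5-[4-(benzyloxy)-3-methoxyphenyl]-4-hydroxy-4-(hydroxymethyl)dihydrofuran-2(3H)-one, via epoxy hydroxy carboxylate 8 (not isolated)
Conditions: LiOH (1.05 equiv), THF–H2O, 0 °C; then aq. NaH2PO4 to pH 7, 0 °C → rt
Reagents that add atoms: lithium hydroxide, [Li+].[OH-]
Why: Hydroxide adds to the C4 carbonyl of 7 much faster than it can remove a C5 proton, so the lactone opens to the C8 alcohol and the C4 carboxylate 8 before an E1cB opening of the epoxide can begin, and in the carboxylate C5–H is no longer acidic. At pH 7 a carboxylate oxygen attacks benzylic C2 from the rear of the C2–O(epoxide) bond while H2PO4− protonates the leaving oxygen: C2–O3 forms, the epoxide oxygen stays on C1 as the hydroxyl, and the acyl group has moved from the C8 oxygen to O3. The closest known reaction type is the lactonisation of β,γ-epoxy acids to β-hydroxy-γ-butyrolactones with inversion at the γ-carbon. Ring A closes in the 5-endo-tet mode (both epoxide carbons enter the new ring); this is the usual course for such acids because the 4-exo alternative at C1 would be a β-lactone formed by substitution at a fully substituted carbon, and the p-alkoxyaryl group loosens the C2–O bond enough for the bent trajectory. C1 keeps the oxygen and the configuration it received in step 3; C2 is inverted (S in 7, R in 9), so it is controlled by the (E) geometry of 6 together with the epoxide face, and the aryl ends cis to the C1 hydroxyl and trans to C8. The step needs attack at C2 and not C1 (secured by ring size and benzylic activation), inversion and not free ionisation (neutral pH keeps the specific-acid pathway slow; should some ionisation occur, C1 is untouched and A1,3 strain in the cation, with OH and not CH2OH eclipsing the aryl, leads to the same C2 epimer), and no Payne migration (hydroxide is used up by the saponification and the C8 oxygen would have to attack fully substituted C1).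

**Step 5**
Reactants: 9 ring A hydroxylactone diol
Product: 10 (4S,5R)-5-[4-(benzyloxy)-3-methoxyphenyl]-4-{[(tert-butyldimethylsilyl)oxy]methyl}-4-hydroxydihydrofuran-2(3H)-one
Conditions: TBSCl (1.1 equiv), imidazole, DMF, 0 °C
Reagents that add atoms: tert-butyldimethylsilyl chloride, CC(C)(C)[Si](C)(C)Cl
Why: Selective silylation of the primary C8 hydroxyl over the tertiary C1 hydroxyl. It blocks acyl migration back to the C8 oxygen and leaves the C1 hydroxyl free for the dianion.

**Step 6**
Reactants: 10 silyl ether; 11 3,4-dimethoxybenzaldehyde (veratraldehyde)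
Product: 12 (3R,4S,5R)-5-[4-(benzyloxy)-3-methoxyphenyl]-4-{[(tert-butyldimethylsilyl)oxy]methyl}-3-[(3,4-dimethoxyphenyl)(hydroxy)methyl]-4-hydroxydihydrofuran-2(3H)-one (both carbinol epimers)
Conditions: LiN(iPr)2 (2.3 equiv), THF, −78 °C; then 11 (1.3 equiv), −78 °C; AcOH, −78 °C
Reagents that add atoms: none
Why: Aldol addition of the alkoxide–enolate dianion of a β-hydroxy lactone (Fráter–Seebach-type); the C1 alkoxide is a poor leaving group, so β-elimination is not expected. With the C2 aryl pseudoequatorial, the cis C1–OLi is pseudoaxial and shields its face, so 11 should add to C5 anti to the alkoxide, which places C6 cis to C8 (C5 = R). The carbinol configuration is left open because step 8 is stereoconvergent.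

**Step 7**
Reactants: 12 aldol adduct
Product: 13 (3R,4S,5R)-5-[4-(benzyloxy)-3-methoxyphenyl]-3-[(3,4-dimethoxyphenyl)(hydroxy)methyl]-4-hydroxy-4-(hydroxymethyl)dihydrofuran-2(3H)-one (both carbinol epimers)
Conditions: HF·pyridine, pyridine, THF, 0 °C → rt
Reagents that add atoms: none
Why: Fluoride cleavage of the primary silyl ether under buffered, weakly acidic conditions, which should avoid retro-aldol cleavage and lactone migration.

**Step 8**
Reactants: 13 triol lactone
Product: 14 (1S,2R,5R,6S)-2-[4-(benzyloxy)-3-methoxyphenyl]-6-(3,4-dimethoxyphenyl)-1-hydroxy-3,7-dioxabicyclo[3.3.0]octan-4-one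
Conditions: 10-camphorsulfonic acid (0.1 equiv), 4 Å molecular sieves, CH2Cl2, 0 °C
Reagents that add atoms: none
Why: Acid-catalysed SN1 etherification: the 3,4-dimethoxybenzylic C6 hydroxyl ionises and the C8 hydroxyl captures the cation (5-exo), closing ring B cis-fused from either C6 epimer. In the cation the small H5 eclipses the aryl (A1,3 strain) while C1 delivers O7, so the aryl should end cis to H5 (exo, C6 = S).

**Step 9**
Reactants: 14 bicyclic hydroxy lactone
Product: 16 (1S,2R,5R,6S)-2-[4-(benzyloxy)-3-methoxyphenyl]-6-(3,4-dimethoxyphenyl)-3,7-dioxabicyclo[3.3.0]octan-1-ol, via lactol 15 (not isolated)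
Conditions: i-Bu2AlH (3 equiv), CH2Cl2, −78 °C, aq. KNaC4H4O6 work-up; then Et3SiH (5 equiv), BF3·OEt2 (2 equiv), CH2Cl2, −78 → −40 °C
Reagents that add atoms: none
Why: Two-stage lactone-to-ether reduction: hydride reduction to the lactol, then ionic hydrogenation of the C4 oxocarbenium ion by the silane. At −78 °C the hemiacetal should ionise far faster than the benzylic ring ethers at C2 and C6, so no stereocentre is touched.

**Step 10**
Reactants: 16 tertiary alcohol
Product: 17 (1S,2R,5R,6S)-2-[4-(benzyloxy)-3-methoxyphenyl]-6-(3,4-dimethoxyphenyl)-3,7-dioxabicyclo[3.3.0]octan-1-yl acetate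
Conditions: Ac2O, 4-(dimethylamino)pyridine, Et3N, CH2Cl2, rt → 40 °C
Reagents that add atoms: acetic anhydride, CC(=O)OC(C)=O
Why: Nucleophile-catalysed acylation through the N-acetylpyridinium ion; the tertiary C1 hydroxyl lies on the convex face and is the only hydroxyl left.

**Step 11**
Reactants: 17 benzyl ether acetate
Product: 18 (1S,2R,5R,6S)-6-(3,4-dimethoxyphenyl)-2-(4-hydroxy-3-methoxyphenyl)-3,7-dioxabicyclo[3.3.0]octan-1-yl acetate (target)
Conditions: H2 (1 atm), 10% Pd/C, EtOAc, rt, stopped after one equivalent of H2
Reagents that add atoms: none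
Why: Hydrogenolysis of the aryl benzyl ether, which under neutral conditions should be cleaved much faster than the cyclic benzylic C2–O3 and C6–O7 bonds; the tertiary acetate is inert.

## Compound list

1 | 4-(benzyloxy)-3-methoxybenzaldehyde (O-benzylvanillin) | COc1cc(C=O)ccc1OCc1ccccc1 | starting material
2 | dimethyl succinate | COC(=O)CCC(=O)OC | starting material
3 | methyl 2-[4-(benzyloxy)-3-methoxyphenyl]-5-oxotetrahydrofuran-3-carboxylate (racemic, diastereomer mixture) | COC(=O)C1CC(=O)OC1c1ccc(OCc2ccccc2)c(OC)c1 | intermediate (not isolated)
4 | (E)-4-[4-(benzyloxy)-3-methoxyphenyl]-3-(methoxycarbonyl)but-3-enoic acid | COC(=O)/C(CC(=O)O)=C/c1ccc(OCc2ccccc2)c(OC)c1 | intermediate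
5 | (E)-4-[4-(benzyloxy)-3-methoxyphenyl]-3-(hydroxymethyl)but-3-enoic acid | OC/C(CC(=O)O)=C/c1ccc(OCc2ccccc2)c(OC)c1 | intermediate (not isolated)
6 | (E)-4-[4-(benzyloxy)-3-methoxybenzylidene]dihydrofuran-2(3H)-one | O=C1C/C(CO1)=C\c1ccc(OCc2ccccc2)c(OC)c1 | intermediate
7 | (2S,3S)-2-[4-(benzyloxy)-3-methoxyphenyl]-1,5-dioxaspiro[2.4]heptan-6-one (aryl cis to the ring CH2C=O) | COc1cc([C@@H]2O[C@@]23COC(=O)C3)ccc1OCc1ccccc1 | intermediate
8 | 2-[(2S,3S)-3-[4-(benzyloxy)-3-methoxyphenyl]-2-(hydroxymethyl)oxiran-2-yl]acetic acid (present as its lithium carboxylate) | COc1cc([C@@H]2O[C@@]2(CC(=O)O)CO)ccc1OCc1ccccc1 | intermediate (not isolated)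
9 | (4S,5R)-5-[4-(benzyloxy)-3-methoxyphenyl]-4-hydroxy-4-(hydroxymethyl)dihydrofuran-2(3H)-one (aryl cis to OH) | COc1cc([C@H]2OC(=O)C[C@@]2(CO)O)ccc1OCc1ccccc1 | intermediate
10 | (4S,5R)-5-[4-(benzyloxy)-3-methoxyphenyl]-4-{[(tert-butyldimethylsilyl)oxy]methyl}-4-hydroxydihydrofuran-2(3H)-one | COc1cc([C@H]2OC(=O)C[C@@]2(CO[Si](C)(C)C(C)(C)C)O)ccc1OCc1ccccc1 | intermediate
11 | 3,4-dimethoxybenzaldehyde (veratraldehyde) | COc1ccc(C=O)cc1OC | starting material
12 | (3R,4S,5R)-5-[4-(benzyloxy)-3-methoxyphenyl]-4-{[(tert-butyldimethylsilyl)oxy]methyl}-3-[(3,4-dimethoxyphenyl)(hydroxy)methyl]-4-hydroxydihydrofuran-2(3H)-one (carbinol epimers) | COc1cc([C@H]2OC(=O)[C@H](C(O)c3ccc(OC)c(OC)c3)[C@@]2(CO[Si](C)(C)C(C)(C)C)O)ccc1OCc1ccccc1 | intermediate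
13 | (3R,4S,5R)-5-[4-(benzyloxy)-3-methoxyphenyl]-3-[(3,4-dimethoxyphenyl)(hydroxy)methyl]-4-hydroxy-4-(hydroxymethyl)dihydrofuran-2(3H)-one (carbinol epimers) | COc1cc([C@H]2OC(=O)[C@H](C(O)c3ccc(OC)c(OC)c3)[C@@]2(CO)O)ccc1OCc1ccccc1 | intermediate
14 | (1S,2R,5R,6S)-2-[4-(benzyloxy)-3-methoxyphenyl]-6-(3,4-dimethoxyphenyl)-1-hydroxy-3,7-dioxabicyclo[3.3.0]octan-4-one | COc1cc([C@H]2OC(=O)[C@@H]3[C@@H](c4ccc(OC)c(OC)c4)OC[C@]23O)ccc1OCc1ccccc1 | intermediate
15 | (1S,2R,5R,6S)-2-[4-(benzyloxy)-3-methoxyphenyl]-6-(3,4-dimethoxyphenyl)-3,7-dioxabicyclo[3.3.0]octane-1,4-diol (C4 anomers) | COc1cc([C@H]2OC(O)[C@@H]3[C@@H](c4ccc(OC)c(OC)c4)OC[C@]23O)ccc1OCc1ccccc1 | intermediate (not isolated)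
16 | (1S,2R,5R,6S)-2-[4-(benzyloxy)-3-methoxyphenyl]-6-(3,4-dimethoxyphenyl)-3,7-dioxabicyclo[3.3.0]octan-1-ol | COc1cc([C@H]2OC[C@@H]3[C@@H](c4ccc(OC)c(OC)c4)OC[C@]23O)ccc1OCc1ccccc1 | intermediate
17 | (1S,2R,5R,6S)-2-[4-(benzyloxy)-3-methoxyphenyl]-6-(3,4-dimethoxyphenyl)-3,7-dioxabicyclo[3.3.0]octan-1-yl acetate | COc1cc([C@H]2OC[C@@H]3[C@@H](c4ccc(OC)c(OC)c4)OC[C@]23OC(C)=O)ccc1OCc1ccccc1 | intermediate
18 | (1S,2R,5R,6S)-6-(3,4-dimethoxyphenyl)-2-(4-hydroxy-3-methoxyphenyl)-3,7-dioxabicyclo[3.3.0]octan-1-yl acetate | COc1cc([C@H]2OC[C@@H]3[C@@H](c4ccc(OC)c(OC)c4)OC[C@]23OC(C)=O)ccc1O | target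

## Step count and least certain steps

Total: 11 steps. Longest linear sequence: 11 steps (1 to 18); 2 and 11 enter as commercial materials.

**Step 4 (key step).** The C2–O bond may ionise ahead of carboxylate attack, which would erode the C2 configuration; capture by water and aryl-assisted rearrangement of the epoxide would drain material further. Fallback: setting out from 7, the lactone is opened with Me2NH in THF at 0 °C to the epoxy hydroxy amide 2-[(2S,3S)-3-[4-(benzyloxy)-3-methoxyphenyl]-2-(hydroxymethyl)oxiran-2-yl]-N,N-dimethylacetamide F1. In dry CH2Cl2 with pyridinium p-toluenesulfonate the neutral amide oxygen, a far better neighbouring group than a carboxylate and used here without water, opens the epoxide at C2 with inversion. Aqueous work-up then releases dimethylamine and gives the lactone, so the route is rejoined at 9.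

**Step 3.** The ketone catalyst may discriminate poorly between the faces of this exocyclic olefin, and at pH 10.5 the double bond of 6 may migrate into conjugation or the epoxide of 7 may open by E1cB. Fallback: setting out from 4, the acid is esterified (Boc2O, 4-(dimethylamino)pyridine, t-BuOH) to the mixed diester 4-tert-butyl 1-methyl (E)-2-[4-(benzyloxy)-3-methoxybenzylidene]butanedioate F2. i-Bu2AlH at −78 °C reduces the conjugated methyl ester in preference to the hindered tert-butyl ester and gives the allylic alcohol tert-butyl (E)-4-[4-(benzyloxy)-3-methoxyphenyl]-3-(hydroxymethyl)but-3-enoate F3. Sharpless asymmetric epoxidation (Ti(OiPr)4, L-(+)-diethyl tartrate, t-BuOOH, 4 Å molecular sieves, CH2Cl2, −20 °C), which by analogy with (E)-cinnamyl alcohol should deliver the (2S,3S) epoxide under non-basic conditions, gives tert-butyl 2-[(2S,3S)-3-[4-(benzyloxy)-3-methoxyphenyl]-2-(hydroxymethyl)oxiran-2-yl]acetate F4. Catalytic 10-camphorsulfonic acid in CH2Cl2 then lets the ester carbonyl open the epoxide at C2 with inversion while the tert-butyl group leaves as 2-methylpropene, and the route is rejoined at 9.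

**Step 6.** Facial selectivity at C5 may be poor, because the CH2OTBS arm on the face to be attacked competes in size with the solvated alkoxide, and the aldolate may revert on warming. Fallback: setting out from 9, the 1,2-diol is acetalised with 3,4-dimethoxybenzaldehyde dimethyl acetal and pyridinium p-toluenesulfonate to the spiro dioxolane (5S,6R)-6-[4-(benzyloxy)-3-methoxyphenyl]-2-(3,4-dimethoxyphenyl)-1,3,7-trioxaspiro[4.4]nonan-8-one F5. LiN(iPr)2 and Me3SiCl at −78 °C give its trimethylsilyl ketene acetal F6, kept cold to prevent β-elimination of the acetal oxygen. Me3SiOTf at −78 °C ionises the acetal, and the oxocarbenium ion on the C8 oxygen is attacked by C5 in an intramolecular Mukaiyama-type aldol reaction. The tether enforces the cis fusion and the C1 oxygen is released as the hydroxyl, so the route is rejoined at 14 and steps 5 to 8 are bypassed.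

**Step 8.** The C6 cation may lose H5 to give the conjugated arylidene lactone, the exo/endo preference may be low, or the lactone may ionise at C2. Fallback: setting out from 13, LiBH4 in THF reduces the lactone to the pentaol (1R,2S,3R)-1-[4-(benzyloxy)-3-methoxyphenyl]-4-(3,4-dimethoxyphenyl)-2,3-bis(hydroxymethyl)butane-1,2,4-triol F7. Catalytic 10-camphorsulfonic acid in CH2Cl2–THF then ionises both benzylic alcohols and each is captured by the primary hydroxyl that can form a five-membered ring (other pairings would give oxetanes). This is the classical double cyclisation to furofurans, with both aryls placed exo by the same A1,3 control. The route is rejoined at 16 and steps 8 and 9 are bypassed, at the price that C2 is set again in the closure and not carried over.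

**Step 9.** The Lewis acid may ionise the benzylic C–O bonds in competition with the lactol, leading to epimerisation or reductive ring opening by the silane. Fallback: setting out from 14, LiAlH4 reduces the lactone to the triol (3S,4R,5S)-3-{(R)-[4-(benzyloxy)-3-methoxyphenyl](hydroxy)methyl}-5-(3,4-dimethoxyphenyl)-4-(hydroxymethyl)tetrahydrofuran-3-ol F8, in which ring B is intact. MsCl (1 equiv) and Et3N in CH2Cl2 at 0 °C sulfonylate the primary C4 hydroxyl selectively and the C2 hydroxyl displaces the sulfonate in a 5-exo-tet closure with retention at C2, without Lewis acid or silane. The route is rejoined at 16.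

## Further compounds

F1 | step 4 | 2-[(2S,3S)-3-[4-(benzyloxy)-3-methoxyphenyl]-2-(hydroxymethyl)oxiran-2-yl]-N,N-dimethylacetamide | COc1cc([C@@H]2O[C@@]2(CC(=O)N(C)C)CO)ccc1OCc1ccccc1
F2 | step 3 | 4-tert-butyl 1-methyl (E)-2-[4-(benzyloxy)-3-methoxybenzylidene]butanedioate | COC(=O)/C(CC(=O)OC(C)(C)C)=C/c1ccc(OCc2ccccc2)c(OC)c1
F3 | step 3 | tert-butyl (E)-4-[4-(benzyloxy)-3-methoxyphenyl]-3-(hydroxymethyl)but-3-enoate | CC(C)(C)OC(=O)C/C(CO)=C\c1ccc(OCc2ccccc2)c(OC)c1
F4 | step 3 | tert-butyl 2-[(2S,3S)-3-[4-(benzyloxy)-3-methoxyphenyl]-2-(hydroxymethyl)oxiran-2-yl]acetate | COc1cc([C@@H]2O[C@@]2(CC(=O)OC(C)(C)C)CO)ccc1OCc1ccccc1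
F5 | step 6 | (5S,6R)-6-[4-(benzyloxy)-3-methoxyphenyl]-2-(3,4-dimethoxyphenyl)-1,3,7-trioxaspiro[4.4]nonan-8-one (acetal epimers) | COc1cc([C@H]2OC(=O)C[C@]23COC(c4ccc(OC)c(OC)c4)O3)ccc1OCc1ccccc1
F6 | step 6 | trimethylsilyl ketene acetal of F5 (8-trimethylsilyloxy-1,3,7-trioxaspiro[4.4]non-8-ene) | COc1cc([C@H]2OC(O[Si](C)(C)C)=C[C@]23COC(c4ccc(OC)c(OC)c4)O3)ccc1OCc1ccccc1
F7 | step 8 | (1R,2S,3R)-1-[4-(benzyloxy)-3-methoxyphenyl]-4-(3,4-dimethoxyphenyl)-2,3-bis(hydroxymethyl)butane-1,2,4-triol (C4 epimers) | COc1cc([C@@H](O)[C@@](O)(CO)[C@H](CO)C(O)c2ccc(OC)c(OC)c2)ccc1OCc1ccccc1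
F8 | step 9 | (3S,4R,5S)-3-{(R)-[4-(benzyloxy)-3-methoxyphenyl](hydroxy)methyl}-5-(3,4-dimethoxyphenyl)-4-(hydroxymethyl)tetrahydrofuran-3-ol | COc1cc([C@@H](O)[C@@]2(O)CO[C@H](c3ccc(OC)c(OC)c3)[C@H]2CO)ccc1OCc1ccccc1
A1 | alternative 1 | C1-hydroxy furofuran with the phenol as acetate | COc1cc([C@H]2OC[C@@H]3[C@@H](c4ccc(OC)c(OC)c4)OC[C@]23O)ccc1OC(C)=O
A2 | alternative 1 | ring A tetrahydrofuran with 3,4-dimethoxybenzyl at C5, C1 hydroxyl and C8 hydroxymethyl, phenol as acetate | COc1cc([C@H]2OC[C@H](Cc3ccc(OC)c(OC)c3)[C@@]2(CO)O)ccc1OC(C)=O
A3 | alternative 2 | C1-hydroxy furofuran benzyl ether (identical with 16) | COc1cc([C@H]2OC[C@@H]3[C@@H](c4ccc(OC)c(OC)c4)OC[C@]23O)ccc1OCc1ccccc1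
A4 | alternative 2 | eight-membered keto enol ether (C1 ketone, Z C4=C5 enol ether, aryls at C2 and C6) | COc1cc([C@H]2O/C=C\[C@@H](c3ccc(OC)c(OC)c3)OCC2=O)ccc1OCc1ccccc1
A5 | alternative 3 | bicyclic ring A lactone with C1 tert-butyldimethylsilyl ether | COc1cc([C@H]2OC(=O)[C@@H]3[C@@H](c4ccc(OC)c(OC)c4)OC[C@]23O[Si](C)(C)C(C)(C)C)ccc1OCc1ccccc1
A6 | alternative 3 | cis-fused 2-aryl cyclobutanone (C1–C2–C4(=O)–C5 ring fused to ring B) | COc1cc([C@H]2C(=O)[C@@H]3[C@@H](c4ccc(OC)c(OC)c4)OC[C@]23O[Si](C)(C)C(C)(C)C)ccc1OCc1ccccc1
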